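Readings and results come from a simulation with constants of no real substance; noise was put on by code.

How much of this flask's slowness at 20% conversion a new charge can undo is your question, and a quick number needs one gain, read as on logarithmic axes.

| flask | starting material | second substrate | enzyme | remark |
|---|---|---|---|---|
| Friday's | 20 mM | 0.50 equiv | 0.05 mol% | the very flask that is asked about, followed so far |
| Saturday's | 20 mM | 0.75 equiv | 0.05 mol% | run made earlier |
| flask | 20 mM | 0.500 equiv | 0.05 mol% |  |

| run | time / min | product / % |
|---|---|---|
| Friday's | 0.167 | 3.2 |
| Friday's | 0.500 | 8.7 |
| Friday's | 0.833 | 12.9 |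
| Friday's | 1.33 | 19.7 |
| Friday's | 2.00 | 26.3 |
| Friday's | 2.50 | 30.7 |
| Saturday's | 0.250 | 5.5 |
| Saturday's | 0.417 | 9.0 |
| Saturday's | 0.667 | 14.2 |
| Saturday's | 1.33 | 24.6 |
| Saturday's | 2.00 | 33.3 |
| Saturday's | 3.00 | 43.5 |

(standard deviation of a reading: 0.5 percentage points)

- factor on the rate of making product when 20% of the starting material are converted if second substrate is charged twice over
- factor on the rate when 20% of the starting material are converted if enzyme is charged at 0.005 mol% instead

- steps thought possible: starting material + enzyme <-> starting complex; second substrate + starting complex <-> ternary complex; ternary complex -> enzyme + product; 2 enzyme <-> resting dimer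
- no earlier run changes the charge of enzyme; that part of a forecast is a guess

Here is my own reckoning. Chords across that level climb at 0.115 min⁻¹ of the charge in Friday's run and 0.157 min⁻¹ in Saturday's. Each unit of product takes one of second substrate, so at that level, as fractions of the starting material charged, Friday's flask has 0.300 of it left and Saturday's 0.550. The logarithm of the rate ratio over the logarithm of that ratio is 0.515. This is the gain, or apparent order: the exponent that turns a ratio of amount left into a ratio of rate. It is a reading and carries the scatter of the points.

Charging twice the second substrate in Friday's flask leaves 0.800 at that level, so I commit to 1.66. No run changes the enzyme, so I simply borrow the gain for the cut to 0.005 mol% and guess 0.306.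

Your forecast gives 1.55 and 0.14, the second on the ground that “the dimer dissociates, so I guess slightly above 0.1”. We part on both, my number being higher than yours on the second substrate and my guess higher than yours on the enzyme.

The flask gives 1.70 and 0.251, on these steps:

    starting material + enzyme ⇌ starting complex (K = 86.5 M⁻¹, k = 14700 M⁻¹ s⁻¹)
    second substrate + starting complex ⇌ ternary complex (K = 624 M⁻¹, k = 27400 M⁻¹ s⁻¹)
    ternary complex → enzyme + product (k = 39.1 s⁻¹)
    2 enzyme ⇌ resting dimer, settled at all times (K = 1.51 × 10⁷ M⁻¹)

In this flask at 0.800 min the resting dimer, the catalyst's resting state, holds 78.1% of the catalyst charged, more than the ternary complex's 11.9%. Borrowed again for a flask with twice the enzyme, the gain of 0.515 gives a factor of 0.700 on the time to that conversion, and that run gives 0.681.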